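**Plan**

- Retrosynthetic cuts: the C15–C15' single bond (sp2–sp2 Stille union of two C20 halves); the C10=C11 and C10'=C11' double bonds (Wittig); the C6–C7 and C6'–C7' bonds (acetylide addition to a ring ketone, then a cation-mediated 1,5-transposition with PPh3·HBr that writes the retro triene); and, in the hydroxylated ring, the two bonds to C5' (one-carbon insertion into a cyclopentanone).
- Enabling feature: in the hydroxylated ring the methyl-bearing sp2 carbon C5' lies between the vinylic C4'H and C6' (the chain-bearing carbon, a carbonyl carbon in the building block), and C6' is flanked on its other side by quaternary C1'. A 2-methylcyclohex-2-enone of this pattern is what results when a C(CH3) unit is inserted between C=O and the only enolisable α-carbon of a 4-silyloxy-2,2-dimethylcyclopentanone.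
- Forward order: cyclopentanone 1 → enone 3 → (S)-hydroxy ketone 5 → ring expansion to six-membered enone 9 → C14 phosphonium salt 14 → C20 stannane 20. Ketoisophorone 21 → C14 keto phosphonium salt 27 → C20 iodide 29. Then 29 + 20 → 30 → target 31.
- Stereochemistry: the only stereocenter (C3', S) is set by copper-catalysed enantioselective β-borylation/oxidation of enone 3 and carried unchanged. Double-bond geometry comes from E-selective alkyne reductions, stereodefined C6 dienals and a final thermal equilibration to the all-E polyene.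

Key step: step 5

Remark: locants C1–C15 (keto half) and C1'–C15' (hydroxy half) follow carotenoid numbering. Steps 8, 12, 16 and 17 may give some Z isomer at C6=C7, C6'=C7', C10=C11 or C10'=C11'; all compounds are drawn as the wanted E isomers, on the assumption that such isomers converge on heating in step 19. The antipode of the ferrocenyl ligand in step 2 is assumed to be chosen, after a test run, as the one that gives the 4S alcohol.

**Step 1**
Reactants: 1 2,2-dimethylcyclopentan-1-one
Product: 3 5,5-dimethylcyclopent-2-en-1-one, via trimethylsilyl enol ether 2 (not isolated)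
Conditions: LiN(i-Pr)2, Me3SiCl, THF, −78 °C; then Pd(OAc)2, MeCN, rt
Reagents that add atoms: none
Why: Saegusa–Ito oxidation; the ketone can enolise only away from the quaternary carbon, so palladation of the single silyl enol ether and β-hydride elimination should give the enone regiospecifically.

**Step 2**
Reactants: 3 5,5-dimethylcyclopent-2-en-1-one
Product: 5 (4S)-4-hydroxy-2,2-dimethylcyclopentan-1-one, via pinacol boronate 4 (not isolated)
Conditions: B2pin2, MeOH, CuCl (cat.), NaOt-Bu (cat.), (R)-1-[(S)-2-(diphenylphosphino)ferrocenyl]ethyldicyclohexylphosphine or its mirror image (cat.), THF, rt; then NaBO3·4H2O, THF/H2O, rt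
Reagents that add atoms: sodium perborate, [Na+].[O-]OB=O
Why: Copper-catalysed enantioselective conjugate borylation of a cyclic enone (the chiral bisphosphine–copper boryl selects the enantioface of the β-carbon), followed by stereoretentive C–B oxidation, should set the carbinol center that becomes C3'.

**Step 3**
Reactants: 5 (4S)-4-hydroxy-2,2-dimethylcyclopentan-1-one
Product: 6 (4S)-4-[(tert-butyldiphenylsilyl)oxy]-2,2-dimethylcyclopentan-1-one
Conditions: t-BuPh2SiCl, imidazole, DMF, rt
Reagents that add atoms: tert-butyl(chloro)diphenylsilane, CC(C)(C)[Si](Cl)(c1ccccc1)c1ccccc1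
Why: Standard silylation of a secondary alcohol; the bulky, acid-resistant silyl ether is chosen to survive organometallic reagents, aluminium hydride and PPh3·HBr later on.

**Step 4**
Reactants: 6 (4S)-4-[(tert-butyldiphenylsilyl)oxy]-2,2-dimethylcyclopentan-1-one
Product: 7 tert-butyl{[(1S)-4,4-dimethyl-3-[(trimethylsilyl)oxy]cyclopent-2-en-1-yl]oxy}diphenylsilane
Conditions: Me3SiOTf, Et3N, CH2Cl2, 0 °C
Reagents that add atoms: trimethylsilyl trifluoromethanesulfonate, C[Si](C)(C)OS(=O)(=O)C(F)(F)F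
Why: Soft enolisation to the only possible silyl enol ether; no free enolate is formed, so β-elimination of the silyloxy group should be avoided.

**Step 5**
Reactants: 7 tert-butyl{[(1S)-4,4-dimethyl-3-[(trimethylsilyl)oxy]cyclopent-2-en-1-yl]oxy}diphenylsilane
Product: 9 (4S)-4-[(tert-butyldiphenylsilyl)oxy]-2,6,6-trimethylcyclohex-2-en-1-one, via chlorocyclopropane 8 (not isolated)
Conditions: MeCHCl2, n-BuLi, Et2O, −35 °C; then toluene, 110 °C, concentration
Reagents that add atoms: 1,1-dichloroethane, CC(Cl)Cl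
Why: 1,1-Dichloroethane is lithiated and loses LiCl to a chloro(methyl)carbenoid that adds to the electron-rich enol ether double bond of 7, giving the 6-chloro-6-methyl-1-silyloxybicyclo[3.1.0]hexane 8; on heating, chloride departs while the shared C1–C5 bond opens disrotatorily (cyclopropyl-to-allyl cation, pushed by the C1 oxygen), and loss of Me3SiCl from the 1-silyloxy-2-methylcyclohexenyl cation leaves enone 9. The closest known reaction type is the halocarbene one-carbon ring expansion of cyclic silyl enol ethers to 2-halo- or 2-methylcycloalk-2-enones. The three-membered ring is closed by [2+1] carbene addition; the six-membered ring is not closed by a cyclisation but arises from the five-membered ring by cleavage of the zero-atom bridge, the inserted carbon becoming the methyl-bearing C2 between the carbonyl carbon and the former α-CH. No stereocenter that survives is created: the cyclopropane centers vanish on opening and the silyloxy-bearing carbon is not touched, so the S configuration from step 2 is carried over. The step needs regiocontrol of enolisation, which the quaternary α-carbon of 6 secures, and it needs chloride on the endo face for the orbital-symmetry-allowed inward rotation of the ring bonds, which chlorocarbenoids should favour; the exo-chloride epimer would not open.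

**Step 6**
Reactants: 9 (4S)-4-[(tert-butyldiphenylsilyl)oxy]-2,6,6-trimethylcyclohex-2-en-1-one; 10 2-methylbut-1-en-3-yne
Product: 12 (4S)-4-[(tert-butyldiphenylsilyl)oxy]-2,6,6-trimethyl-1-(3-methylbut-3-en-1-yn-1-yl)cyclohex-2-en-1-ol (both C1 epimers), via lithium acetylide 11 (not isolated)
Conditions: 10, n-BuLi, THF, −78 °C; then 9, −78 to 0 °C; H2O
Reagents that add atoms: none
Why: 1,2-Addition of a slim lithium acetylide to the hindered, non-enolisable enone carbonyl; the new carbinol center is of no consequence because it is planarised in step 8.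

**Step 7**
Reactants: 12 (4S)-4-[(tert-butyldiphenylsilyl)oxy]-2,6,6-trimethyl-1-(3-methylbut-3-en-1-yn-1-yl)cyclohex-2-en-1-ol
Product: 13 (4S)-4-[(tert-butyldiphenylsilyl)oxy]-2,6,6-trimethyl-1-[(1E)-3-methylbuta-1,3-dien-1-yl]cyclohex-2-en-1-ol
Conditions: NaAlH2(OCH2CH2OMe)2, THF, 0 °C to rt; aq KNaC4H4O6
Reagents that add atoms: none
Why: Alkoxide-directed trans-hydroalumination of a propargylic alcohol should give the E-alkene only and leave the isopropenyl group and the silyl ether alone.

**Step 8**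
Reactants: 13 (4S)-4-[(tert-butyldiphenylsilyl)oxy]-2,6,6-trimethyl-1-[(1E)-3-methylbuta-1,3-dien-1-yl]cyclohex-2-en-1-ol
Product: 14 [(2E,4E)-4-{(4S)-4-[(tert-butyldiphenylsilyl)oxy]-2,6,6-trimethylcyclohex-2-en-1-ylidene}-2-methylbut-2-en-1-yl]triphenylphosphonium bromide
Conditions: PPh3·HBr, CH2Cl2, 0 °C to rt
Reagents that add atoms: triphenylphosphine hydrobromide, Br.c1ccc(cc1)P(c1ccccc1)c1ccccc1
Why: SN1 substitution with allylic (1,5) transposition, as in the classical conversion of tertiary vinyl carbinols into polyenyl phosphonium salts: the doubly allylic tertiary alcohol ionises to a pentadienyl cation that has no ring β-hydrogen to lose, and PPh3 should capture the unhindered CH2 terminus, installing the exocyclic C6'=C7' and the C8'=C9' double bonds of the retro system.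

**Step 9**
Reactants: 15 (2E)-3-methylpent-2-en-4-yn-1-ol
Product: 16 (2E,4E)-3-methyl-5-(tributylstannyl)penta-2,4-dien-1-ol
Conditions: Bu3SnH, PdCl2(PPh3)2 (cat.), THF, 0 °C
Reagents that add atoms: tributyltin hydride, CCCC[SnH](CCCC)CCCC
Why: Palladium-catalysed syn-hydrostannation of a terminal alkyne should place tin at the terminal carbon with E geometry.

**Step 10**
Reactants: 16 (2E,4E)-3-methyl-5-(tributylstannyl)penta-2,4-dien-1-ol
Product: 17 (2E,4E)-3-methyl-5-(tributylstannyl)penta-2,4-dienal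
Conditions: MnO2, CH2Cl2, rt
Reagents that add atoms: none
Why: Chemoselective MnO2 oxidation of an allylic alcohol, which leaves the alkenylstannane and the alkene geometry intact.

**Step 11**
Reactants: 17 (2E,4E)-3-methyl-5-(tributylstannyl)penta-2,4-dienal (part of the batch)
Product: 18 (2E,4E)-5-iodo-3-methylpenta-2,4-dienal
Conditions: iodine (I2), CH2Cl2, 0 °C, dark; aq Na2S2O3
Reagents that add atoms: iodine, II
Why: Iododestannylation proceeds by ipso substitution with retention of the alkene geometry.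

**Step 12**
Reactants: 14 hydroxy-ring C14 phosphonium bromide (as in step 8); 17 (2E,4E)-3-methyl-5-(tributylstannyl)penta-2,4-dienal
Product: 20 tert-butyl{[(1S,4E)-4-[(2E,4E,6E,8E)-3,7-dimethyl-9-(tributylstannyl)nona-2,4,6,8-tetraen-1-ylidene]-3,5,5-trimethylcyclohex-2-en-1-yl]oxy}diphenylsilane, via phosphorus ylide 19 (not isolated)
Conditions: NaN(SiMe3)2, THF, −78 °C; then 17, −78 to 0 °C
Reagents that add atoms: none
Why: Wittig olefination of a polyenyl ylide at its α-carbon with an enal, the standard chain-building reaction of carotenoid synthesis, should form C10'=C11'.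

**Step 13**
Reactants: 21 2,6,6-trimethylcyclohex-2-ene-1,4-dione (ketoisophorone)
Product: 22 7,9,9-trimethyl-1,4-dioxaspiro[4.5]dec-6-en-8-one
Conditions: HOCH2CH2OH, p-TsOH (cat.), benzene, reflux, Dean–Stark
Reagents that add atoms: ethane-1,2-diol, OCCO
Why: Selective ketalisation of the less hindered C4 carbonyl; the C1 carbonyl is shielded by the gem-dimethyl carbon and the C2 methyl group.

**Step 14**
Reactants: 22 7,9,9-trimethyl-1,4-dioxaspiro[4.5]dec-6-en-8-one; 10 2-methylbut-1-en-3-yne
Product: 24 8-(3-methylbut-3-en-1-yn-1-yl)-7,9,9-trimethyl-1,4-dioxaspiro[4.5]dec-6-en-8-ol (racemic), via bromomagnesium acetylide 23 (not isolated)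
Conditions: 10, EtMgBr, THF, 0 to 40 °C; then 22, 0 °C to rt; H2O
Reagents that add atoms: none
Why: 1,2-Addition of an alkynylmagnesium bromide, made by deprotonating the terminal alkyne with ethylmagnesium bromide, to the remaining hindered enone carbonyl, a well-used Grignard reaction of this monoketal; the ketal is inert to the reagent and the racemic carbinol center is removed in step 16.

**Step 15**
Reactants: 24 8-(3-methylbut-3-en-1-yn-1-yl)-7,9,9-trimethyl-1,4-dioxaspiro[4.5]dec-6-en-8-ol
Product: 25 8-[(1E)-3-methylbuta-1,3-dien-1-yl]-7,9,9-trimethyl-1,4-dioxaspiro[4.5]dec-6-en-8-ol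
Conditions: NaAlH2(OCH2CH2OMe)2, THF, 0 °C to rt; aq KNaC4H4O6
Reagents that add atoms: none
Why: Alkoxide-directed trans-hydroalumination of the propargylic alcohol to the E-alkene; the ketal is inert to hydride.

**Step 16**
Reactants: 25 8-[(1E)-3-methylbuta-1,3-dien-1-yl]-7,9,9-trimethyl-1,4-dioxaspiro[4.5]dec-6-en-8-ol
Product: 27 [(2E,4E)-2-methyl-4-(2,6,6-trimethyl-4-oxocyclohex-2-en-1-ylidene)but-2-en-1-yl]triphenylphosphonium bromide, via ketal phosphonium bromide 26 (not isolated)
Conditions: PPh3·HBr, CH2Cl2, 0 °C to rt; then acetone/H2O, rt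
Reagents that add atoms: triphenylphosphine hydrobromide, Br.c1ccc(cc1)P(c1ccccc1)c1ccccc1; water, O
Why: The same SN1 substitution with 1,5-transposition as in step 8 is run first under anhydrous conditions, while the ketal still lets the carbinol ionise, and the vinylogous ketal is then hydrolysed by the residual acid.

**Step 17**
Reactants: 27 keto-ring C14 phosphonium bromide (as in step 16); 18 (2E,4E)-5-iodo-3-methylpenta-2,4-dienal
Product: 29 (4E)-4-[(2E,4E,6E,8E)-9-iodo-3,7-dimethylnona-2,4,6,8-tetraen-1-ylidene]-3,5,5-trimethylcyclohex-2-en-1-one, via phosphorus ylide 28 (not isolated)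
Conditions: NaN(SiMe3)2, THF, −78 °C; then 18, −78 °C to rt
Reagents that add atoms: none
Why: Wittig olefination forming C10=C11; ylides conjugated to a ring ketone through the polyene still condense at the carbon next to phosphorus, as in the manufacture of oxo-carotenoids, and a non-nucleophilic base is used so that the iodide is not displaced.

**Step 18**
Reactants: 29 keto-ring C20 iodide (as in step 17); 20 hydroxy-ring C20 stannane (as in step 12)
Product: 30 (3'S,6E,6'E)-3'-[(tert-butyldiphenylsilyl)oxy]-4',5'-didehydro-4,5'-retro-β,β-caroten-3-one (all-E)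
Conditions: Pd2(dba)3 (cat.), AsPh3, NMP, rt, dark
Reagents that add atoms: none
Why: Stille coupling of an alkenyl iodide with an alkenylstannane under zerovalent palladium forms the C15–C15' bond between two sp2 carbons with retention of geometry on both partners, under neutral conditions that the dienone and the silyl ether tolerate.

**Step 19**
Reactants: 30 silyl ether of the target (as in step 18)
Product: 31 (3'S,6E,6'E)-3'-hydroxy-4',5'-didehydro-4,5'-retro-β,β-caroten-3-one (all-E; the target)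
Conditions: Bu4NF, AcOH, THF, 0 °C to rt; then heptane/EtOAc, 80 °C, argon, dark; crystallisation
Reagents that add atoms: none
Why: Buffered fluoride desilylation avoids both acid (which would ionise the polyene-conjugated allylic alcohol) and strong base, and the final heating should equilibrate residual Z isomers to the all-E form, in which the in-plane ring methyl groups avoid the chain.

**Compound list**

1 | 2,2-dimethylcyclopentan-1-one | O=C1CCCC1(C)C | starting material
2 | [(5,5-dimethylcyclopent-1-en-1-yl)oxy]trimethylsilane | C[Si](C)(C)OC1=CCCC1(C)C | intermediate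
3 | 5,5-dimethylcyclopent-2-en-1-one | O=C1C=CCC1(C)C | intermediate
4 | (4S)-2,2-dimethyl-4-(4,4,5,5-tetramethyl-1,3,2-dioxaborolan-2-yl)cyclopentan-1-one | O=C1C[C@@H](B2OC(C)(C)C(C)(C)O2)CC1(C)C | intermediate
5 | (4S)-4-hydroxy-2,2-dimethylcyclopentan-1-one | O=C1C[C@@H](O)CC1(C)C | intermediate
6 | (4S)-4-[(tert-butyldiphenylsilyl)oxy]-2,2-dimethylcyclopentan-1-one | O=C1C[C@@H](O[Si](c2ccccc2)(c2ccccc2)C(C)(C)C)CC1(C)C | intermediate
7 | tert-butyl{[(1S)-4,4-dimethyl-3-[(trimethylsilyl)oxy]cyclopent-2-en-1-yl]oxy}diphenylsilane | C[Si](C)(C)OC1=C[C@@H](O[Si](c2ccccc2)(c2ccccc2)C(C)(C)C)CC1(C)C | intermediate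
8 | (4S)-4-[(tert-butyldiphenylsilyl)oxy]-6-chloro-2,2,6-trimethyl-1-[(trimethylsilyl)oxy]bicyclo[3.1.0]hexane (epimers at the cyclopropane carbons) | C[Si](C)(C)OC12C(C)(Cl)C1[C@@H](O[Si](c3ccccc3)(c3ccccc3)C(C)(C)C)CC2(C)C | intermediate
9 | (4S)-4-[(tert-butyldiphenylsilyl)oxy]-2,6,6-trimethylcyclohex-2-en-1-one | CC1=C[C@@H](O[Si](c2ccccc2)(c2ccccc2)C(C)(C)C)CC(C)(C)C1=O | intermediate
10 | 2-methylbut-1-en-3-yne | C=C(C)C#C | starting material
11 | lithium 3-methylbut-3-en-1-yn-1-ide | [Li]C#CC(C)=C | intermediate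
12 | (4S)-4-[(tert-butyldiphenylsilyl)oxy]-2,6,6-trimethyl-1-(3-methylbut-3-en-1-yn-1-yl)cyclohex-2-en-1-ol (both C1 epimers) | CC1=C[C@@H](O[Si](c2ccccc2)(c2ccccc2)C(C)(C)C)CC(C)(C)C1(O)C#CC(C)=C | intermediate
13 | (4S)-4-[(tert-butyldiphenylsilyl)oxy]-2,6,6-trimethyl-1-[(1E)-3-methylbuta-1,3-dien-1-yl]cyclohex-2-en-1-ol (both C1 epimers) | CC1=C[C@@H](O[Si](c2ccccc2)(c2ccccc2)C(C)(C)C)CC(C)(C)C1(O)/C=C/C(C)=C | intermediate
14 | [(2E,4E)-4-{(4S)-4-[(tert-butyldiphenylsilyl)oxy]-2,6,6-trimethylcyclohex-2-en-1-ylidene}-2-methylbut-2-en-1-yl]triphenylphosphonium bromide | [Br-].c1ccccc1[P+](c1ccccc1)(c1ccccc1)C/C(C)=C/C=C1/C(C)=C[C@@H](O[Si](c2ccccc2)(c2ccccc2)C(C)(C)C)CC1(C)C | intermediate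
15 | (2E)-3-methylpent-2-en-4-yn-1-ol | C#C/C(C)=C/CO | starting material
16 | (2E,4E)-3-methyl-5-(tributylstannyl)penta-2,4-dien-1-ol | CCCC[Sn](CCCC)(CCCC)/C=C/C(C)=C/CO | intermediate
17 | (2E,4E)-3-methyl-5-(tributylstannyl)penta-2,4-dienal | CCCC[Sn](CCCC)(CCCC)/C=C/C(C)=C/C=O | intermediate
18 | (2E,4E)-5-iodo-3-methylpenta-2,4-dienal | I/C=C/C(C)=C/C=O | intermediate
19 | ylide of 14 (triphenylphosphonio methanide at C10') | c1ccccc1[P+](c1ccccc1)(c1ccccc1)[CH-]/C(C)=C/C=C1/C(C)=C[C@@H](O[Si](c2ccccc2)(c2ccccc2)C(C)(C)C)CC1(C)C | intermediate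
20 | tert-butyl{[(1S,4E)-4-[(2E,4E,6E,8E)-3,7-dimethyl-9-(tributylstannyl)nona-2,4,6,8-tetraen-1-ylidene]-3,5,5-trimethylcyclohex-2-en-1-yl]oxy}diphenylsilane | CCCC[Sn](CCCC)(CCCC)/C=C/C(C)=C/C=C/C(C)=C/C=C1/C(C)=C[C@@H](O[Si](c2ccccc2)(c2ccccc2)C(C)(C)C)CC1(C)C | intermediate
21 | 2,6,6-trimethylcyclohex-2-ene-1,4-dione (ketoisophorone) | CC1=CC(=O)CC(C)(C)C1=O | starting material
22 | 7,9,9-trimethyl-1,4-dioxaspiro[4.5]dec-6-en-8-one | CC1=CC2(OCCO2)CC(C)(C)C1=O | intermediate
23 | bromo(3-methylbut-3-en-1-yn-1-yl)magnesium | C=C(C)C#C[Mg]Br | intermediate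
24 | 8-(3-methylbut-3-en-1-yn-1-yl)-7,9,9-trimethyl-1,4-dioxaspiro[4.5]dec-6-en-8-ol (racemic) | CC1=CC2(OCCO2)CC(C)(C)C1(O)C#CC(C)=C | intermediate
25 | 8-[(1E)-3-methylbuta-1,3-dien-1-yl]-7,9,9-trimethyl-1,4-dioxaspiro[4.5]dec-6-en-8-ol (racemic) | CC1=CC2(OCCO2)CC(C)(C)C1(O)/C=C/C(C)=C | intermediate
26 | [(2E,4E)-2-methyl-4-(7,9,9-trimethyl-1,4-dioxaspiro[4.5]dec-6-en-8-ylidene)but-2-en-1-yl]triphenylphosphonium bromide | [Br-].c1ccccc1[P+](c1ccccc1)(c1ccccc1)C/C(C)=C/C=C1/C(C)=CC2(OCCO2)CC1(C)C | intermediate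
27 | [(2E,4E)-2-methyl-4-(2,6,6-trimethyl-4-oxocyclohex-2-en-1-ylidene)but-2-en-1-yl]triphenylphosphonium bromide | [Br-].c1ccccc1[P+](c1ccccc1)(c1ccccc1)C/C(C)=C/C=C1/C(C)=CC(=O)CC1(C)C | intermediate
28 | ylide of 27 (triphenylphosphonio methanide at C10) | c1ccccc1[P+](c1ccccc1)(c1ccccc1)[CH-]/C(C)=C/C=C1/C(C)=CC(=O)CC1(C)C | intermediate
29 | (4E)-4-[(2E,4E,6E,8E)-9-iodo-3,7-dimethylnona-2,4,6,8-tetraen-1-ylidene]-3,5,5-trimethylcyclohex-2-en-1-one | I/C=C/C(C)=C/C=C/C(C)=C/C=C1/C(C)=CC(=O)CC1(C)C | intermediate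
30 | (3'S,6E,6'E)-3'-[(tert-butyldiphenylsilyl)oxy]-4',5'-didehydro-4,5'-retro-β,β-caroten-3-one (all-E) | CC1=CC(=O)CC(C)(C)\C1=C/C=C(C)/C=C/C=C(C)/C=C/C=C/C(C)=C/C=C/C(C)=C/C=C1/C(C)=C[C@@H](O[Si](c2ccccc2)(c2ccccc2)C(C)(C)C)CC1(C)C | intermediate
31 | (3'S,6E,6'E)-3'-hydroxy-4',5'-didehydro-4,5'-retro-β,β-caroten-3-one (all-E) | CC1=CC(=O)CC(C)(C)\C1=C/C=C(C)/C=C/C=C(C)/C=C/C=C/C(C)=C/C=C/C(C)=C/C=C1/C(C)=C[C@@H](O)CC1(C)C | target

**Step count and risks**

Total step count: 19. Longest linear sequence: 11 steps (steps 1–8, 12, 18, 19).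

Steps most likely to fail:

Step 5. The carbenoid may add with chloride mainly on the exo face, and that epimer cannot open to a cis-cyclohexenyl cation; butyllithium may also cleave the silyl enol ether before the carbenoid adds. The fallback inserts the carbon with dibromocarbene, in which one bromide is necessarily endo, and introduces the methyl group afterwards by cross-coupling. It sets out from 7: CHBr3 and KOt-Bu in pentane at −20 °C should give (4S)-6,6-dibromo-4-[(tert-butyldiphenylsilyl)oxy]-2,2-dimethyl-1-[(trimethylsilyl)oxy]bicyclo[3.1.0]hexane F1. Warming F1 in toluene with pyridine should open it to (4S)-2-bromo-4-[(tert-butyldiphenylsilyl)oxy]-6,6-dimethylcyclohex-2-en-1-one F2. Suzuki–Miyaura methylation of F2 (MeB(OH)2, PdCl2(dppf), K3PO4, dioxane, 80 °C) comes back to the route at 9.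

Step 8 (and its twin, step 16). Ionisation may be followed by capture of the cation at an internal position, by proton loss to anhydro products, or by loss of the silyl ether. The fallback builds the retro triene by stepwise olefination of the ring ketone, with no tertiary cation. It sets out from 9: Peterson olefination with the lithium enolate of ethyl (trimethylsilyl)acetate (LiN(i-Pr)2, THF, −78 °C to rt) should give ethyl (2E)-2-{(4S)-4-[(tert-butyldiphenylsilyl)oxy]-2,6,6-trimethylcyclohex-2-en-1-ylidene}acetate F3. Reduction with i-Bu2AlH gives (2E)-2-{(4S)-4-[(tert-butyldiphenylsilyl)oxy]-2,6,6-trimethylcyclohex-2-en-1-ylidene}ethan-1-ol F4, and MnO2 gives (2E)-2-{(4S)-4-[(tert-butyldiphenylsilyl)oxy]-2,6,6-trimethylcyclohex-2-en-1-ylidene}acetaldehyde F5. Wittig reaction with Ph3P=C(Me)CO2Et gives ethyl (2E,4E)-4-{(4S)-4-[(tert-butyldiphenylsilyl)oxy]-2,6,6-trimethylcyclohex-2-en-1-ylidene}-2-methylbut-2-enoate F6, and i-Bu2AlH gives (2E,4E)-4-{(4S)-4-[(tert-butyldiphenylsilyl)oxy]-2,6,6-trimethylcyclohex-2-en-1-ylidene}-2-methylbut-2-en-1-ol F7. As a primary allylic alcohol, F7 should give the phosphonium salt with PPh3·HBr by direct substitution, coming back to the route at 14.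

Step 18. The Stille union of two long polyenes may suffer from homocoupling, protodestannylation or decomposition of the hexaenyl iodide. The fallback assembles the C40 chain by two Wittig condensations on a central C12 dialdehyde. It sets out from 16: iodine in CH2Cl2 gives (2E,4E)-5-iodo-3-methylpenta-2,4-dien-1-ol F8. Stille coupling of F8 with a second portion of 16 gives (2E,4E,6E,8E)-3,8-dimethyldeca-2,4,6,8-tetraene-1,10-diol F9, and MnO2 gives (2E,4E,6E,8E)-3,8-dimethyldeca-2,4,6,8-tetraenedial F10. Condensation of F10, used in excess, with ylide 28 gives (2E,4E,6E,8E,10E,12E)-3,8,12-trimethyl-14-(2,6,6-trimethyl-4-oxocyclohex-2-en-1-ylidene)tetradeca-2,4,6,8,10,12-hexaenal F11. Condensation of F11 with ylide 19 comes back to the route at 30.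

Further compounds
F1 | step 5 | (4S)-6,6-dibromo-4-[(tert-butyldiphenylsilyl)oxy]-2,2-dimethyl-1-[(trimethylsilyl)oxy]bicyclo[3.1.0]hexane | C[Si](C)(C)OC12C(Br)(Br)C1[C@@H](O[Si](c3ccccc3)(c3ccccc3)C(C)(C)C)CC2(C)C
F2 | step 5 | (4S)-2-bromo-4-[(tert-butyldiphenylsilyl)oxy]-6,6-dimethylcyclohex-2-en-1-one | BrC1=C[C@@H](O[Si](c2ccccc2)(c2ccccc2)C(C)(C)C)CC(C)(C)C1=O
F3 | step 8 | ethyl (2E)-2-{(4S)-4-[(tert-butyldiphenylsilyl)oxy]-2,6,6-trimethylcyclohex-2-en-1-ylidene}acetate | CCOC(=O)/C=C1/C(C)=C[C@@H](O[Si](c2ccccc2)(c2ccccc2)C(C)(C)C)CC1(C)C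
F4 | step 8 | (2E)-2-{(4S)-4-[(tert-butyldiphenylsilyl)oxy]-2,6,6-trimethylcyclohex-2-en-1-ylidene}ethan-1-ol | OC/C=C1/C(C)=C[C@@H](O[Si](c2ccccc2)(c2ccccc2)C(C)(C)C)CC1(C)C
F5 | step 8 | (2E)-2-{(4S)-4-[(tert-butyldiphenylsilyl)oxy]-2,6,6-trimethylcyclohex-2-en-1-ylidene}acetaldehyde | O=C/C=C1/C(C)=C[C@@H](O[Si](c2ccccc2)(c2ccccc2)C(C)(C)C)CC1(C)C
F6 | step 8 | ethyl (2E,4E)-4-{(4S)-4-[(tert-butyldiphenylsilyl)oxy]-2,6,6-trimethylcyclohex-2-en-1-ylidene}-2-methylbut-2-enoate | CCOC(=O)/C(C)=C/C=C1/C(C)=C[C@@H](O[Si](c2ccccc2)(c2ccccc2)C(C)(C)C)CC1(C)C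
F7 | step 8 | (2E,4E)-4-{(4S)-4-[(tert-butyldiphenylsilyl)oxy]-2,6,6-trimethylcyclohex-2-en-1-ylidene}-2-methylbut-2-en-1-ol | OC/C(C)=C/C=C1/C(C)=C[C@@H](O[Si](c2ccccc2)(c2ccccc2)C(C)(C)C)CC1(C)C
F8 | step 18 | (2E,4E)-5-iodo-3-methylpenta-2,4-dien-1-ol | I/C=C/C(C)=C/CO
F9 | step 18 | (2E,4E,6E,8E)-3,8-dimethyldeca-2,4,6,8-tetraene-1,10-diol | OC/C=C(C)/C=C/C=C/C(C)=C/CO
F10 | step 18 | (2E,4E,6E,8E)-3,8-dimethyldeca-2,4,6,8-tetraenedial | O=C/C=C(C)/C=C/C=C/C(C)=C/C=O
F11 | step 18 | (2E,4E,6E,8E,10E,12E)-3,8,12-trimethyl-14-(2,6,6-trimethyl-4-oxocyclohex-2-en-1-ylidene)tetradeca-2,4,6,8,10,12-hexaenal | CC1=CC(=O)CC(C)(C)\C1=C/C=C(C)/C=C/C=C(C)/C=C/C=C/C(C)=C/C=O
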